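**Plan**

- Enabling feature: C3 of the pyranone (ring C) carries all of ring B and lies between C2 and C4. C3 plus ring B is therefore one carbene carbon placed into the C2=C3 enol bond of a benzofuran-3-one that already holds ring A, O1, C2 and the future C4.
- Retrosynthetic cuts, in order: the two O–MOM bonds; the C5'–CH2 bond of the prenyl group (Stille); then C2–C3 and C3–C4 together, giving a 3-silyloxybenzofuran and a 3-aryl-3-chlorodiazirine.
- Forward, ring A: benzofuranone 1 is MOM-protected, O-methylated and silylated to enol ether 4.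
- Forward, ring B: aldehyde 5 is methylated, MOM-protected and taken through nitrile and amidine to diazirine 12.
- Ring C arises last: carbon insertion expands the furan of 4 to the pyranone and gives bromoisoflavone 16; prenylation and MOM removal finish.
- Stereochemistry: the target has no stereocentre and no stereogenic double bond, so nothing has to be set.

Key step: step 9

Assumption: diazirine 12, like other electron-rich 3-aryl-3-chlorodiazirines, is taken to be too labile to store; it is made immediately before step 9 and handled only as a cold solution. Compounds 1, 5 and 17 are taken as purchased.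

**Route**

Step 1
Reactants: 1 4,6-dihydroxy-1-benzofuran-3(2H)-one
Product: 2 4-hydroxy-6-(methoxymethoxy)-1-benzofuran-3(2H)-one
Conditions: MOMCl (1.05 equiv), iPr2NEt, DMF, 0 °C
Reagents that add atoms: chloromethyl methyl ether, COCCl
Why: Williamson-type MOM ether formation; the 6-hydroxyl, para to the ketone and not hydrogen-bonded, is the more acidic phenol and should react first with one equivalent of electrophile, while the weak amine base does not enolise C2.

Step 2
Reactants: 2 4-hydroxy-6-(methoxymethoxy)-1-benzofuran-3(2H)-one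
Product: 3 4-methoxy-6-(methoxymethoxy)-1-benzofuran-3(2H)-one
Conditions: Me2SO4, K2CO3, DME, 60 °C
Reagents that add atoms: dimethyl sulfate, COS(=O)(=O)OC
Why: Williamson O-methylation of the remaining, only weakly chelated 4-hydroxyl; phenoxide O-alkylation of hydroxybenzofuran-3-ones under carbonate should outrun alkylation at C2, and the MOM ether is inert to base.

Step 3
Reactants: 3 4-methoxy-6-(methoxymethoxy)-1-benzofuran-3(2H)-one
Product: 4 3-(tert-butyldimethylsilyloxy)-4-methoxy-6-(methoxymethoxy)-1-benzofuran
Conditions: TBSOTf, Et3N, CH2Cl2, −78 to 0 °C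
Reagents that add atoms: tert-butyldimethylsilyl trifluoromethanesulfonate, CC(C)(C)[Si](C)(C)OS(=O)(=O)C(F)(F)F
Why: Silyl enol ether formation by soft enolisation (silyl triflate with a tertiary amine); O-silylation of the C3 ketone is driven by aromatisation to the benzofuran, and the aryl MOM ether should tolerate the amine-buffered triflate at low temperature.

Step 4
Reactants: 5 3-bromo-4,5-dihydroxybenzaldehyde
Product: 6 3-bromo-5-hydroxy-4-methoxybenzaldehyde
Conditions: MeI (1.05 equiv), Li2CO3, DMF, 40 °C
Reagents that add atoms: iodomethane, CI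
Why: Regioselective Williamson methylation; the 4-hydroxyl, para to the aldehyde and ortho to bromine, is the most acidic, so the weak base Li2CO3 should ionise and methylate only that oxygen.

Step 5
Reactants: 6 3-bromo-5-hydroxy-4-methoxybenzaldehyde
Product: 7 3-bromo-4-methoxy-5-(methoxymethoxy)benzaldehyde
Conditions: MOMCl, iPr2NEt, CH2Cl2, 0 °C to rt
Reagents that add atoms: chloromethyl methyl ether, COCCl
Why: MOM ether formation (Williamson-type alkylation under amine base) at the only remaining phenol.

Step 6
Reactants: 7 3-bromo-4-methoxy-5-(methoxymethoxy)benzaldehyde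
Product: 8 3-bromo-4-methoxy-5-(methoxymethoxy)benzonitrile
Conditions: I2, aq NH3, THF, rt
Reagents that add atoms: ammonia, N
Why: Oxidative conversion of an aldehyde into a nitrile with iodine in aqueous ammonia (N-iodination of the aldimine, then loss of HI); the basic medium leaves the MOM ether and the aryl bromide untouched.

Step 7
Reactants: 8 3-bromo-4-methoxy-5-(methoxymethoxy)benzonitrile
Product: 10 3-bromo-4-methoxy-5-(methoxymethoxy)benzamidinium chloride, via lithium N,N'-bis(trimethylsilyl)amidinate 9 (not isolated)
Conditions: LiN(SiMe3)2, THF, 0 °C to rt; then MeOH, NH4Cl, rt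
Reagents that add atoms: lithium bis(trimethylsilyl)amide, [Li]N([Si](C)(C)C)[Si](C)(C)C; ammonium chloride, [NH4+].[Cl-]
Why: Amidine synthesis by addition of a silylamide to a nitrile; methanolysis of the N-silyl groups with NH4Cl as the only proton source should release the amidinium chloride without an acid strong enough to cleave the MOM ether.

Step 8
Reactants: 10 3-bromo-4-methoxy-5-(methoxymethoxy)benzamidinium chloride
Product: 12 3-[3-bromo-4-methoxy-5-(methoxymethoxy)phenyl]-3-chloro-3H-diazirine, via N,N'-dichloroamidine 11 (not isolated)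
Conditions: aq NaOCl, LiCl, DMSO, 0 °C to rt; extraction into pentane, kept cold and dark, not concentrated to dryness
Reagents that add atoms: sodium hypochlorite, [Na+].[O-]Cl; lithium chloride, [Li+].[Cl-] (chloride pool for the C–Cl bond)
Why: Graham oxidation; hypochlorite chlorinates both amidine nitrogens, base closes the N–N bond and chloride returns at carbon, while the basic medium spares the MOM ether and the amidinium-deactivated ring should resist chlorination.

Step 9
Reactants: 4 3-(tert-butyldimethylsilyloxy)-4-methoxy-6-(methoxymethoxy)-1-benzofuran; 12 3-[3-bromo-4-methoxy-5-(methoxymethoxy)phenyl]-3-chloro-3H-diazirine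
Product: 16 5'-bromo-5,4'-dimethoxy-7,3'-bis(methoxymethoxy)isoflavone, via arylchlorocarbene 13 (not isolated), via chlorocyclopropane 14 (not isolated), via 4-silyloxybenzopyrylium chloride 15 (not isolated)
Conditions: 4 (1.5 equiv), Na2CO3, MeCN, 50 °C, slow addition of the solution of 12, dark
Reagents that add atoms: none
Why: Proposed new method: thermal loss of N2 from 12 gives the singlet arylchlorocarbene 13, which adds [2+1] across the C2=C3 enol ether bond of 4 to give chlorocyclopropane 14; departure of chloride with disrotatory two-electron opening of the former C2–C3 bond gives the 4-silyloxybenzopyrylium chloride 15, and chloride then takes the silyl group to leave chromone 16 at the correct oxidation level. The closest known reaction types are the arylchlorocarbene single-carbon insertion into indoles and pyrroles (Ciamician–Dennstedt-type expansion to 3-arylquinolines and 3-arylpyridines) and the dihalocarbene ring expansion of cyclic silyl enol ethers to α-halo enones. The pyranone ring is closed not by a cyclisation but by ring expansion: the cyclopropane bond shared with the furan breaks, so the five-membered ring becomes six-membered with the new C2–C3 and C3–C4 bonds in place. No stereocentre survives, since both cyclopropane epimers converge on the same planar cation, the endo-chloro epimer by the concerted path and the exo-chloro epimer by oxygen-assisted stepwise ionisation. The step needs chemoselective cyclopropanation of the enol ether over the arenes, which its two oxygen donors should secure, and the aryl carbon must end between C2 and C4, which follows because only the ring-fusion bond can break. Solid Na2CO3 shields the MOM groups and the enol ether from adventitious HCl, and ring B carries bromine in place of the prenyl group because the carbene would also add to a trisubstituted alkene.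

Step 10
Reactants: 16 5'-bromo-5,4'-dimethoxy-7,3'-bis(methoxymethoxy)isoflavone; 17 tributyl(3-methylbut-2-en-1-yl)stannane
Product: 18 5,4'-dimethoxy-7,3'-bis(methoxymethoxy)-5'-(3-methylbut-2-en-1-yl)isoflavone
Conditions: Pd(PPh3)4 (10 mol %), DMF, 95 °C
Reagents that add atoms: none
Why: Stille cross-coupling; zerovalent palladium inserts into the aryl bromide, the prenyl group is transferred from tin through its unsubstituted α-carbon and reductive elimination forms the C5'–CH2 bond, with MOM ethers and chromone inert.

Step 11
Reactants: 18 5,4'-dimethoxy-7,3'-bis(methoxymethoxy)-5'-(3-methylbut-2-en-1-yl)isoflavone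
Product: 19 7-hydroxy-3-[3-hydroxy-4-methoxy-5-(3-methylbut-2-en-1-yl)phenyl]-5-methoxy-4H-chromen-4-one
Conditions: 2 M aq HCl, MeOH–THF, 45 °C
Reagents that add atoms: none
Why: Acid-catalysed acetal cleavage (MOM removal by transacetalisation to methanol); dilute acid should cleave both aryl MOM ethers and leave the aryl methyl ethers, the chromone and the prenyl group, which has no ortho hydroxyl to cyclise onto it.

**Compound list**

1 | 4,6-dihydroxy-1-benzofuran-3(2H)-one | O=C1COc2cc(O)cc(O)c12 | starting material
2 | 4-hydroxy-6-(methoxymethoxy)-1-benzofuran-3(2H)-one | O=C1COc2cc(OCOC)cc(O)c12 | intermediate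
3 | 4-methoxy-6-(methoxymethoxy)-1-benzofuran-3(2H)-one | COc1cc(OCOC)cc2OCC(=O)c12 | intermediate
4 | 3-(tert-butyldimethylsilyloxy)-4-methoxy-6-(methoxymethoxy)-1-benzofuran | COc1cc(OCOC)cc2occ(O[Si](C)(C)C(C)(C)C)c12 | intermediate
5 | 3-bromo-4,5-dihydroxybenzaldehyde | O=Cc1cc(O)c(O)c(Br)c1 | starting material
6 | 3-bromo-5-hydroxy-4-methoxybenzaldehyde | O=Cc1cc(O)c(OC)c(Br)c1 | intermediate
7 | 3-bromo-4-methoxy-5-(methoxymethoxy)benzaldehyde | O=Cc1cc(OCOC)c(OC)c(Br)c1 | intermediate
8 | 3-bromo-4-methoxy-5-(methoxymethoxy)benzonitrile | N#Cc1cc(OCOC)c(OC)c(Br)c1 | intermediate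
9 | lithium N,N'-bis(trimethylsilyl)-3-bromo-4-methoxy-5-(methoxymethoxy)benzamidinate | C[Si](C)(C)N=C(c1cc(OCOC)c(OC)c(Br)c1)N([Li])[Si](C)(C)C | intermediate (not isolated)
10 | 3-bromo-4-methoxy-5-(methoxymethoxy)benzamidinium chloride | [Cl-].NC(=[NH2+])c1cc(OCOC)c(OC)c(Br)c1 | intermediate
11 | N,N'-dichloro-3-bromo-4-methoxy-5-(methoxymethoxy)benzamidine | ClN=C(NCl)c1cc(OCOC)c(OC)c(Br)c1 | intermediate (not isolated)
12 | 3-[3-bromo-4-methoxy-5-(methoxymethoxy)phenyl]-3-chloro-3H-diazirine | ClC1(N=N1)c2cc(OCOC)c(OC)c(Br)c2 | intermediate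
13 | [3-bromo-4-methoxy-5-(methoxymethoxy)phenyl]chlorocarbene | Cl[C]c1cc(OCOC)c(OC)c(Br)c1 | intermediate (not isolated)
14 | 1-[3-bromo-4-methoxy-5-(methoxymethoxy)phenyl]-6b-(tert-butyldimethylsilyloxy)-1-chloro-6-methoxy-4-(methoxymethoxy)-1a,6b-dihydro-1H-cyclopropa[b][1]benzofuran (racemic, cis-fused, both epimers at the chlorine-bearing carbon) | COc1cc(OCOC)cc2OC3C(Cl)(c4cc(OCOC)c(OC)c(Br)c4)C3(O[Si](C)(C)C(C)(C)C)c12 | intermediate (not isolated)
15 | 3-[3-bromo-4-methoxy-5-(methoxymethoxy)phenyl]-4-(tert-butyldimethylsilyloxy)-5-methoxy-7-(methoxymethoxy)chromenylium chloride | COc1cc(OCOC)cc2[o+]cc(-c3cc(OCOC)c(OC)c(Br)c3)c(O[Si](C)(C)C(C)(C)C)c12.[Cl-] | intermediate (not isolated)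
16 | 5'-bromo-5,4'-dimethoxy-7,3'-bis(methoxymethoxy)isoflavone, i.e. 3-[3-bromo-4-methoxy-5-(methoxymethoxy)phenyl]-5-methoxy-7-(methoxymethoxy)-4H-chromen-4-one | COc1cc(OCOC)cc2occ(-c3cc(OCOC)c(OC)c(Br)c3)c(=O)c12 | intermediate
17 | tributyl(3-methylbut-2-en-1-yl)stannane | CCCC[Sn](CCCC)(CCCC)CC=C(C)C | starting material
18 | 5,4'-dimethoxy-7,3'-bis(methoxymethoxy)-5'-(3-methylbut-2-en-1-yl)isoflavone | COc1cc(OCOC)cc2occ(-c3cc(OCOC)c(OC)c(CC=C(C)C)c3)c(=O)c12 | intermediate
19 | 7-hydroxy-3-[3-hydroxy-4-methoxy-5-(3-methylbut-2-en-1-yl)phenyl]-5-methoxy-4H-chromen-4-one | COc1c(O)cc(-c2coc3cc(O)cc(OC)c3c2=O)cc1CC=C(C)C | target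

**Count**

Total steps: 11 (steps 1–3 for ring A, steps 4–8 for ring B, steps 9–11 after the union).
Longest linear sequence: 8 steps (5 to 19, steps 4–11).

**Steps most likely to fail**

Step 9 (the proposed carbon insertion). The carbene may be consumed by unreacted diazirine (azine formation) before it meets the enol ether. The enol ether may lose its silyl group before cyclopropanation, or the exo-chloro cyclopropane may fail to ionise. The fallback is the oxidative chalcone rearrangement, all known chemistry; it sets out from aldehyde 7 and comes back at 16.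
- Commercial 1-(2,4-dihydroxy-6-methoxyphenyl)ethanone F1 would be MOM-protected at its unchelated 4-hydroxyl (MOMCl, iPr2NEt) to 1-[2-hydroxy-6-methoxy-4-(methoxymethoxy)phenyl]ethanone F2.
- Claisen–Schmidt condensation of F2 with 7 (KOH, EtOH) would give (E)-3-[3-bromo-4-methoxy-5-(methoxymethoxy)phenyl]-1-[2-hydroxy-6-methoxy-4-(methoxymethoxy)phenyl]prop-2-en-1-one F3.
- Tl(NO3)3·3H2O in MeOH/HC(OMe)3 (trivalent thallium, oxidative 1,2-aryl shift) would convert F3 into racemic 2-[3-bromo-4-methoxy-5-(methoxymethoxy)phenyl]-1-[2-hydroxy-6-methoxy-4-(methoxymethoxy)phenyl]-3,3-dimethoxypropan-1-one F4.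
- HCl in MeOH at 60 °C would close the pyranone and strip both MOM groups to give 5'-bromo-7,3'-dihydroxy-5,4'-dimethoxyisoflavone F5.
- MOMCl with iPr2NEt would then return F5 to 16.

Step 8 (Graham oxidation). Hypochlorite may chlorinate the alkoxy-substituted ring, or the electron-rich diazirine may lose nitrogen during extraction. The fallback gives up the diazirine as carbene source; it sets out from aldehyde 7 and comes back at 16. Deoxygenative dichlorination of 7 ((COCl)2, catalytic Ph3PO, CHCl3) would give 1-bromo-5-(dichloromethyl)-2-methoxy-3-(methoxymethoxy)benzene F6. α-Elimination of HCl from F6 with KOtBu in pentane at 0 °C in the presence of enol ether 4 would generate the same arylchlorocarbene as its carbenoid. Cyclopropane 14 would then form and, on warming in MeCN, open through 15 to 16.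

Step 10 (Stille prenylation). Transmetalation through the γ-carbon would lead to the reverse-prenyl (1,1-dimethylallyl) isomer, and slow oxidative addition into the ortho-alkoxy bromide would allow protodebromination. The fallback separates C–C coupling from construction of the trisubstituted alkene; it sets out from 16 and comes back at 18. Stille coupling of 16 with allyltributylstannane (Pd(PPh3)4, DMF), which has no regiochemical ambiguity, would give 5'-allyl-5,4'-dimethoxy-7,3'-bis(methoxymethoxy)isoflavone F7. Cross-metathesis of F7 with excess 2-methylbut-2-ene (second-generation Grubbs catalyst, (H2IMes)(PCy3)Cl2Ru=CHPh, CH2Cl2, 40 °C) would then give 18.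

**Further compounds**

F1 | step 9 | 1-(2,4-dihydroxy-6-methoxyphenyl)ethanone | CC(=O)c1c(O)cc(O)cc1OC
F2 | step 9 | 1-[2-hydroxy-6-methoxy-4-(methoxymethoxy)phenyl]ethanone | CC(=O)c1c(O)cc(OCOC)cc1OC
F3 | step 9 | (E)-3-[3-bromo-4-methoxy-5-(methoxymethoxy)phenyl]-1-[2-hydroxy-6-methoxy-4-(methoxymethoxy)phenyl]prop-2-en-1-one | COCOc1cc(O)c(C(=O)/C=C/c2cc(OCOC)c(OC)c(Br)c2)c(OC)c1
F4 | step 9 | 2-[3-bromo-4-methoxy-5-(methoxymethoxy)phenyl]-1-[2-hydroxy-6-methoxy-4-(methoxymethoxy)phenyl]-3,3-dimethoxypropan-1-one (racemic) | COCOc1cc(O)c(C(=O)C(C(OC)OC)c2cc(OCOC)c(OC)c(Br)c2)c(OC)c1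
F5 | step 9 | 5'-bromo-7,3'-dihydroxy-5,4'-dimethoxyisoflavone | COc1cc(O)cc2occ(-c3cc(O)c(OC)c(Br)c3)c(=O)c12
F6 | step 8 | 1-bromo-5-(dichloromethyl)-2-methoxy-3-(methoxymethoxy)benzene | ClC(Cl)c1cc(OCOC)c(OC)c(Br)c1
F7 | step 10 | 5'-allyl-5,4'-dimethoxy-7,3'-bis(methoxymethoxy)isoflavone | COc1cc(OCOC)cc2occ(-c3cc(OCOC)c(OC)c(CC=C)c3)c(=O)c12
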